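- The flask is closed, so the substrate charged is conserved, and the four columns read together show whether much of it stands elsewhere; larch at 4.00 h sums to 100.6%, which within the scatter shows no large amount outside them.

| flask | substrate | free catalyst | remark | time |
|---|---|---|---|---|
| ash | 0.053 M | 1.5 mM | run made earlier |  |
| larch | 0.053 M | 3.4 mM | run made earlier |  |
| midnight | 0.053 M | 2.3 mM |  | 8.0 h |
| summer | 0.053 M | 2.3 mM |  | 5.0 h |

| run | time / h | target / % | catalyst intermediate A / % | over-reaction product / % | substrate / % |
|---|---|---|---|---|---|
| ash | 0.333 | 1.4 | 0.5 | 1.0 | 96.6 |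
| ash | 0.667 | 4.0 | 1.8 | 1.5 | 94.6 |
| ash | 1.00 | 6.2 | 1.7 | 0 | 93.3 |
| ash | 2.00 | 12.7 | 2.4 | 0.6 | 87.7 |
| ash | 4.00 | 23.7 | 0.6 | 1.1 | 75.0 |
| larch | 0.333 | 4.5 | 3.6 | 0 | 92.7 |
| larch | 1.00 | 12.4 | 2.8 | 1.1 | 83.3 |
| larch | 2.00 | 25.7 | 2.5 | 2.4 | 71.2 |
| larch | 3.00 | 33.2 | 1.3 | 4.8 | 60.3 |
| larch | 4.00 | 37.2 | 2.3 | 10.0 | 51.1 |

(standard deviation of a reading: 1 percentage point)



* which of these there is most of at the end, counted by the substrate in it, midnight (target / catalyst intermediate A / over-reaction product / substrate)
* which of these there is most of at the end, counted by the substrate in it, summer (target / catalyst intermediate A / over-reaction product / substrate)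
* the largest of these amounts at the end, in percent of the substrate charged, midnight
* the largest of these amounts at the end, in percent of the substrate charged, summer

- I follow one substrate molecule and ask first for its chance of leaving substrate. I take that loss as pseudo-first-order, with a chance proportional to catalyst × time, the catalyst-hours.
- The last readings give 0.0479 mM⁻¹ h⁻¹ in ash and 0.0494 mM⁻¹ h⁻¹ in larch, and I carry their mean, 0.0487 mM⁻¹ h⁻¹, the loss constant per catalyst-hour.
- The two readings bracket summer's substrate between 56.7% and 57.6%. The mean gives 57.1%, more than the 42.9% that has left it, so in summer substrate stays ahead of target.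
- Midnight's substrate comes to 40.8%, and the next fork matters: target or over-reaction product. Over the same 4.00 h, ash reads 1.1% and larch 10.0%, so I let this step run on catalyst-hours too.
- Midnight has more catalyst-hours than larch. The product appears late, so for my estimate I take larch's reading unchanged as a low edge, 10.0%, and scale it by the square of the catalyst-hours for a high edge, 18.3%.
- With larch's 2.3% of intermediate taken off the low edge, midnight's target lies between 38.5% and 49.2%. The low edge falls below substrate, but I commit to target, near 43.8%.
- The forecast, target at 44.5% for midnight and substrate at 56.8% for summer, stands inside these brackets: “Midnight narrowly favours target”.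
- The flasks give target at 45.5% for midnight and substrate at 57.1% for summer, both inside the brackets.

    substrate + free catalyst ⇌ catalyst intermediate A (K = 980 M⁻¹, k = 88.0 M⁻¹ h⁻¹)
    catalyst intermediate A ⇌ catalyst intermediate B (K = 1.50, k = 12.0 h⁻¹)
    catalyst intermediate B → free catalyst + target (k = 18.0 h⁻¹)
    free catalyst ⇌ dormant form (K = 0.480, k = 0.0980 h⁻¹)
    free catalyst + target → free catalyst + over-reaction product (k = 45.0 M⁻¹ h⁻¹)

- At 5.00 h in summer, target is made 3.13 times faster than it is used up, each step taken net. So at that point a molecule reaching target is still gained faster than it is lost, while 57.1% remains substrate, against my 57.1%. The flask with 0.0039 M of free catalyst, held for 5.0 h, has more catalyst-hours than midnight; the carried constant gives it 38.7% substrate, and it holds 36.4% substrate and 46.9% target.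

All runs come from a simulation from invented constants, and the scatter is random.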